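## The problem

The target is an oxolane in which every ring carbon is a stereocenter: O1, C2 (4-hydroxyphenyl), C3 (2,4-dihydroxybenzoyl), C4 (4-hydroxybenzyl) and C5 (2,4-dihydroxyphenyl), configured 2S,3S,4S,5R. This means 2,3-trans, 3,4-trans and 4,5-cis, with the two ring-bound aryl groups on the same face. Three of these relationships are the ones sterics would choose, but the C4 benzyl/C5 aryl pair is cis and must be made under kinetic control and then shielded from equilibration. C5 is the weak point: it is a benzylic ether carbon on an ortho,para-dioxygenated ring, so a Brønsted or Lewis acid can ionise C5–O1 and return the trans isomer. C3 lies alpha to the ketone and trans to both neighbours, so it corrects itself, but the same ketone turns O1 into a beta leaving group (ring opening through C2–O1). The aroyl group should therefore appear late and never meet strong base. Five phenols, four of them on two resorcinol rings, need protecting groups that leave without acid or base, and the electron-rich rings exclude electrophilic oxidants. C2 and C3 form a 1,2-pair that an aldol reaction can set absolutely; once in place they can steer C4 through a cyclic transition state, and C5 must be set against C4 in the ring-forming event itself. The enabling feature is the C4 benzyl group: C4–CH2Ar is what a C4=CH–Ar styrene leaves behind after a carbon radical adds at C4 and the benzylic radical takes up hydrogen. C5, benzylic and alpha to O1, is an ideal radical site that a carboxyl group can mark and release.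

## Retrosynthesis

**Target 25 to hexabenzyl ether 24.** The six phenolic O–H bonds are traced back to O–benzyl bonds. Benzyl is preferred over acetal, silyl or acyl protection because it leaves by neutral hydrogenolysis, whereas acid would ionise C5–O1 and base would open the beta-alkoxy ketone. Compound 24 is no simpler in skeleton, but it has no acidic hydrogen and tolerates organometallic and radical steps. The forward reaction must cleave six aryl benzyl ethers while sparing the two ring benzylic C–O bonds and the ketone.

**Ketone 24 to carbinol 23, then to aldehyde 19 and arylmagnesium bromide 22.** The bond between the carbonyl carbon and the resorcinol ring is cut after lowering the oxidation level by one step. The alternative of carrying the ketone through the ring closure would put an acidic H3 next to a beta-oxygen and a radical-accepting carbonyl into the key step. The cut removes one aryl ring and the ketone and leaves a one-carbon stub at C3. Reagent 22 comes from bromide 21, and 21 from 4-bromoresorcinol 20. The forward addition must outrun enolisation of a beta-alkoxy aldehyde; the carbinol configuration of 23 is irrelevant.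

**Aldehyde 19 to alcohol 18 to silyl ether 17.** No skeletal bond is cut; the formyl group is traced to a silyloxymethyl group. A silyl ether is inert to carbenoids, hydroxide, radicals and photocatalysts, so C3 can cross the middle of the route as a bystander. The forward steps are a fluoride desilylation and a buffered oxidation.

**Oxolane 17 to acid 16 (key disconnection).** C4–C5 is cut. Cutting O1–C5 instead would call for a cationic etherification, which would deliver the thermodynamic 4,5-trans isomer. Cutting C2–C3 or C3–C4 would separate the pair that an aldol sets best. The C4–C5 cut uses the benzyl group as the trace of a styrene and the C5–H as the trace of a carboxyl group. It opens the ring and removes two stereocenters, leaving an acyclic ether whose only relevant stereocenters are the aldol pair. The forward reaction must close 5-exo with 2,4-cis, 3,4-trans and 4,5-cis selectivity, and hydrogen must reach the radical only after cyclisation.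

**Acid 16 to ester 15, then to alcohol 11 and diazo ester 14.** The O1–C5 ether bond is cut at the acid carbon, which corresponds to a carbenoid O–H insertion. A Williamson alkylation is the neighbour; it would pit a hindered secondary alkoxide, prone to silyl migration, against an enolisable alpha-halo ester. The cut divides the molecule into a two-stereocenter alcohol and an achiral diazo ester, which comes from ester 13 and this from commercial acid 12. The insertion needs no stereocontrol, because the acid carbon becomes planar in the key step, but it must prefer the hydroxyl group over the alkene and over C–H bonds.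

**Alcohol 11 to diol 10 to aldol adduct 9, then to imide 7 and aldehyde 1.** The C2–C3 bond (oxolane numbering) is cut. The two centers are syn in the open chain, which is the natural outcome of an auxiliary-controlled boron aldol, and the styryl group rides in on the enolate. This removes both stereocenters and leaves an achiral acyl unit and a commercial aldehyde. The forward sequence needs alpha-selective reaction of a dienolate, reductive removal of the auxiliary and silylation of the primary hydroxyl only.

**Imide 7 to acid 4 and oxazolidinone 5; acid 4 to aldehyde 1 and phosphonium salt 2.** The N-acyl bond and the alkene are cut. Aldehyde 1 thus supplies both 4-oxygenated phenyl rings, once as electrophile in the olefination and once in the aldol. The olefination should give the E alkene, but the geometry is not carried into the target.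

## Roads not taken

**Alternative 1:** The cut runs through C4–C5 and C2–C3 together.
- Forward step: aldehyde A4 (2,4-bis(benzyloxy)benzaldehyde) would be condensed with the Z-allylic diol A3 to the dioxolane acetal A2. SnCl4 would open the acetal to an oxocarbenium ion on O1, the alkene would attack it (C4–C5), and a pinacol-type shift of C2 onto C3 would contract the ring and expel the allylic carbinol carbon as the formyl group of A1.
- Merits: two C–C bonds, the ring and three stereocenters form in one step. A1 is the same compound as aldehyde 19, so this road would reach 19 without the silyl ether detour and in clearly fewer steps.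
- Weak points for this target:
  - The alkene of A2 is 1,2-disubstituted and offers no cation-stabilising group at C3, so the Prins step lacks the stabilised cation on which this cascade normally relies.
  - C2 carries a 4-alkoxyphenyl group. The competing oxonia-Cope/aldol pathway, in which C2 becomes an aryl-stabilised oxocarbenium carbon, is therefore easy and would loosen the link between the configuration of A3 and C2.
  - The 4,5-cis relationship depends on the Z alkene reacting through a single chair. The C5–O1 bond of A1 remains exposed to SnCl4, which can reionise it and drain the cis isomer to trans.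
  - A3 needs its own enantioselective synthesis with a Z alkene.
- Comparison: in step count and bond economy this road is better. The chosen plan sets against it that C2 and C3 come from a dependable auxiliary aldol, that C4–C5 forms under neutral conditions at room temperature, and that no Lewis acid meets the C5 ether. It pays for this with the protecting-group detour.

**Alternative 2:** The cut is O1–C5 and C2–C3.
- Forward step: Sn(OTf)2 would activate the trans cyclopropane diester A6. The oxygen of aldehyde 1 would open it at the aryl-bearing carbon with inversion (O1–C5), and the malonate carbon would close onto the aldehyde carbon (C2–C3) to give the oxolane diester A5.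
- Merits: the step is convergent and stereospecific. The 2,5-cis arrangement and, through the trans geometry of A6, the 4,5-cis arrangement are delivered by mechanism. In this respect the road is stronger than the chosen plan, whose C5 selectivity rests on a transition-state preference.
- Weak points:
  - The donor ring is a resorcinol; even as the diacetate it favours full ionisation of the cyclopropane, which would epimerise A6 and forfeit the inversion.
  - The vicinal benzyl group hinders backside attack.
  - A6 is a trisubstituted, enantiopure cyclopropane that simple malonate-carbenoid addition to a 1,2-disubstituted alkene does not provide.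
  - After the annulation C3 carries two esters. One must be removed by hot, nucleophilic dealkoxycarbonylation next to a beta-alkoxy group. The other must become the aryl ketone while the aryl acetates are exchanged for groups that survive an aryl organometallic.
- Comparison: the end game would be at least as long as the chosen one and harsher. The chosen plan offers milder downstream chemistry and an absolute configuration fixed by a recoverable auxiliary, at the price of a less certain C5.

**Alternative 3:** The cut is C3–C4 in the sense of a ring contraction.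
- Forward step: the 4-aryl-5,6-dihydro-2H-pyran A8 would be treated with the trivalent iodine reagent PhI(OH)OTs in methanol. Iodine adds to the alkene and methanol to the aryl-bearing carbon. The benzyl-bearing ring carbon then migrates to the alkene neighbour with loss of PhI, which contracts the ring and unveils the aryl ketone of A7.
- Merits: A7 is identical with hexabenzyl ketone 24, one hydrogenolysis from the target. The ketone arises at the correct oxidation level without an organometallic step, and the migrating carbon keeps its configuration. This is the shortest end game of the four plans.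
- Weak points:
  - The reagent is an electrophilic oxidant that releases TsOH. A8 contains four alkoxy-activated rings, two of them resorcinol ethers that react readily with aryl-iodine electrophiles.
  - C2 of A8 is an allylic and benzylic ether carbon and C6 a resorcinyl benzylic ether carbon; both can be ionised by the acid.
  - The aryl group on the alkene is so electron-rich that the benzylic cation may be captured twice by methanol instead of triggering migration.
  - A8 already holds three stereocenters including the cis aryl/benzyl pair, so the stereochemical problem is moved into a six-membered ring and not solved.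
- Comparison: the chosen plan has the longer end game, but it creates the stereocenters in the same steps that build the skeleton and never exposes the arenes to an electrophilic oxidant or the ring ethers to acid.

Key step: step 10

Remark on the chemistry: the alkene geometry of 4, the configuration at the acetate carbon of 15 and 16, and the carbinol configuration of 23 do not reach the target; these positions are carried as formed.

## Route

Step 1
Reactants: 1 4-(benzyloxy)benzaldehyde; 2 (2-carboxyethyl)triphenylphosphonium bromide
Product: 4 (3E)-4-[4-(benzyloxy)phenyl]but-3-enoic acid, via phosphonium ylide carboxylate 3 (not isolated)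
Conditions: KOt-Bu (2.2 equiv), THF, 0 °C → rt; then aq. HCl
Reagents that add atoms: none
Why: Wittig olefination of a carboxylate-bearing ylide with an aromatic aldehyde, which should give mainly the E beta,gamma-unsaturated acid; crystallisation should remove the minor Z isomer, and the geometry is not carried into the target.

Step 2
Reactants: 4 (3E)-4-[4-(benzyloxy)phenyl]but-3-enoic acid; 5 (4S)-4-benzyl-1,3-oxazolidin-2-one
Product: 7 (4S)-4-benzyl-3-{(3E)-4-[4-(benzyloxy)phenyl]but-3-enoyl}-1,3-oxazolidin-2-one, via mixed pivalic anhydride 6 (not isolated)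
Conditions: t-BuCOCl, Et3N, THF, −20 °C; then 5, LiCl, −20 °C → rt
Reagents that add atoms: none
Why: N-acylation of the oxazolidinone through the mixed anhydride with LiCl/Et3N needs no strong base, so the alkene should stay out of conjugation; if part of it moves, both isomers give the same dienolate in step 3.

Step 3
Reactants: 7 (4S)-4-benzyl-3-{(3E)-4-[4-(benzyloxy)phenyl]but-3-enoyl}-1,3-oxazolidin-2-one; 1 4-(benzyloxy)benzaldehyde
Product: 9 (4S)-4-benzyl-3-[(2S,3E)-4-[4-(benzyloxy)phenyl]-2-{(S)-[4-(benzyloxy)phenyl](hydroxy)methyl}but-3-enoyl]-1,3-oxazolidin-2-one, via dibutylboron Z-dienolate 8 (not isolated)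
Conditions: Bu2BOTf, i-Pr2NEt, CH2Cl2, −78 → 0 °C; 1, −78 → 0 °C; then pH 7 buffer, MeOH, 30% H2O2, 0 °C
Reagents that add atoms: none
Why: Evans syn aldol: the Z boron dienolate reacts at its alpha carbon through a closed Zimmerman–Traxler chair, and the benzyl group of the (S)-auxiliary shields one enolate face; this should set the 2S center (later C3) and the S carbinol center (later C2) in a syn relationship.

Step 4
Reactants: 9 (4S)-4-benzyl-3-[(2S,3E)-4-[4-(benzyloxy)phenyl]-2-{(S)-[4-(benzyloxy)phenyl](hydroxy)methyl}but-3-enoyl]-1,3-oxazolidin-2-one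
Product: 10 (1S,2R,3E)-1,4-bis[4-(benzyloxy)phenyl]-2-(hydroxymethyl)but-3-en-1-ol
Conditions: LiBH4, MeOH (1 equiv), THF, 0 °C
Reagents that add atoms: none
Why: Reductive cleavage of the N-acyl oxazolidinone by LiBH4 attacks the exocyclic carbonyl, frees the primary alcohol and returns the auxiliary; neither stereocenter is touched (the descriptor at C2 changes by priority only).

Step 5
Reactants: 10 (1S,2R,3E)-1,4-bis[4-(benzyloxy)phenyl]-2-(hydroxymethyl)but-3-en-1-ol
Product: 11 (1S,2R,3E)-1,4-bis[4-(benzyloxy)phenyl]-2-{[(tert-butyldimethylsilyl)oxy]methyl}but-3-en-1-ol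
Conditions: TBSCl, imidazole, CH2Cl2, 0 °C
Reagents that add atoms: tert-butyldimethylsilyl chloride, CC(C)(C)[Si](C)(C)Cl
Why: Silylation is much faster at the primary hydroxyl than at the hindered benzylic secondary one, which stays free for the ether formation.

Step 6
Reactants: 12 2-(2,4-dihydroxyphenyl)acetic acid
Product: 13 benzyl 2-[2,4-bis(benzyloxy)phenyl]acetate
Conditions: BnBr (3.3 equiv), K2CO3, DMF, rt → 50 °C
Reagents that add atoms: benzyl bromide, BrCc1ccccc1
Why: Williamson O-alkylation of both phenols and of the carboxylate in one operation; the ester also prevents lactonisation onto the ortho oxygen.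

Step 7
Reactants: 13 benzyl 2-[2,4-bis(benzyloxy)phenyl]acetate
Product: 14 benzyl 2-[2,4-bis(benzyloxy)phenyl]-2-diazoacetate
Conditions: 4-AcNHC6H4SO2N3, DBU, MeCN, 0 °C → rt
Reagents that add atoms: 4-acetamidobenzenesulfonyl azide, CC(=O)Nc1ccc(cc1)S(=O)(=O)N=[N+]=[N-]
Why: Regitz diazo transfer to the DBU-generated arylacetate enolate, the standard entry to aryldiazoacetates.

Step 8
Reactants: 11 (1S,2R,3E)-1,4-bis[4-(benzyloxy)phenyl]-2-{[(tert-butyldimethylsilyl)oxy]methyl}but-3-en-1-ol; 14 benzyl 2-[2,4-bis(benzyloxy)phenyl]-2-diazoacetate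
Product: 15 benzyl 2-[2,4-bis(benzyloxy)phenyl]-2-{[(1S,2R,3E)-1,4-bis[4-(benzyloxy)phenyl]-2-{[(tert-butyldimethylsilyl)oxy]methyl}but-3-en-1-yl]oxy}acetate (both epimers at the acetate carbon)
Conditions: Rh2(OAc)4 (1 mol %), CH2Cl2, rt, slow addition of 14 (2 equiv)
Reagents that add atoms: none
Why: Rhodium-carbenoid O–H insertion: the donor/acceptor carbenoid is captured by the free hydroxyl through an oxonium ylide faster than it cyclopropanates a trans-1,2-disubstituted alkene, and C–O bond formation at the carbinol oxygen leaves both existing centers untouched. The new center forms unselectively and is erased in step 10; slow addition of excess 14 should offset carbenoid lost to other pathways.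

Step 9
Reactants: 15 benzyl 2-[2,4-bis(benzyloxy)phenyl]-2-{[(1S,2R,3E)-1,4-bis[4-(benzyloxy)phenyl]-2-{[(tert-butyldimethylsilyl)oxy]methyl}but-3-en-1-yl]oxy}acetate
Product: 16 2-[2,4-bis(benzyloxy)phenyl]-2-{[(1S,2R,3E)-1,4-bis[4-(benzyloxy)phenyl]-2-{[(tert-butyldimethylsilyl)oxy]methyl}but-3-en-1-yl]oxy}acetic acid (both epimers at the acid carbon)
Conditions: LiOH·H2O, THF/MeOH/H2O, rt; then 0.5 M HCl to pH 4, 0 °C
Reagents that add atoms: lithium hydroxide, [Li+].[OH-]
Why: Ester saponification; aryl benzyl ethers and the primary silyl ether tolerate aqueous hydroxide at room temperature, and the cold, mild acidification avoids ionising the benzylic ether.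

Step 10
Reactants: 16 2-[2,4-bis(benzyloxy)phenyl]-2-{[(1S,2R,3E)-1,4-bis[4-(benzyloxy)phenyl]-2-{[(tert-butyldimethylsilyl)oxy]methyl}but-3-en-1-yl]oxy}acetic acid
Product: 17 tert-butyl{[(2S,3R,4S,5R)-2-[4-(benzyloxy)phenyl]-4-[4-(benzyloxy)benzyl]-5-[2,4-bis(benzyloxy)phenyl]oxolan-3-yl]methoxy}dimethylsilane
Conditions: Ir[dF(CF3)ppy]2(dtbbpy)PF6 (1 mol %), 2,4,6-(i-Pr)3C6H2SH (20 mol %), K2HPO4 (0.5 equiv), degassed DMF (0.02 M), 450 nm LEDs, rt
Reagents that add atoms: none
Why: Photoredox decarboxylative radical cyclisation with thiol hydrogen-atom transfer, the reaction type of decarboxylative Giese additions and hydrodecarboxylations of alpha-oxy acids: the excited trivalent iridium complex oxidises the carboxylate of 16, CO2 is lost, and a planar C5 radical stabilised by O1 and the aryl ring results, so both acid epimers converge. This nucleophilic radical closes the oxolane by 5-exo-trig addition to the internal styrene carbon C4, forming C4–C5 and a 4-alkoxybenzylic radical that the arenethiol quenches; divalent iridium then reduces the thiyl radical and 16 reprotonates the thiolate, so both catalytic cycles close without net oxidant or reductant. C4 is under substrate control: in the chair-like Beckwith–Houk transition state the C2 aryl and C3 silyloxymethyl groups, trans to each other, are both pseudo-equatorial, which places the new benzyl group cis to the C2 aryl and trans to the C3 substituent. C5 is set in the same transition state, where a substituent on the radical carbon prefers the orientation that leads to the 4,5-cis product. This kinetic preference is the selectivity the step most needs, it is of moderate size, and it is supported by all three substituent effects pointing to one chair. Cyclisation must precede hydrogen transfer, which the low loading of a hindered thiol and the high dilution are chosen to secure. The alkene geometry is not transferred, and no acid is present that could equilibrate C5 afterwards.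

Step 11
Reactants: 17 tert-butyl{[(2S,3R,4S,5R)-2-[4-(benzyloxy)phenyl]-4-[4-(benzyloxy)benzyl]-5-[2,4-bis(benzyloxy)phenyl]oxolan-3-yl]methoxy}dimethylsilane
Product: 18 [(2S,3R,4S,5R)-2-[4-(benzyloxy)phenyl]-4-[4-(benzyloxy)benzyl]-5-[2,4-bis(benzyloxy)phenyl]oxolan-3-yl]methanol
Conditions: Bu4NF, THF, 0 °C → rt
Reagents that add atoms: none
Why: Fluoride-induced desilylation; no other group in 17 responds to Bu4NF.

Step 12
Reactants: 18 [(2S,3R,4S,5R)-2-[4-(benzyloxy)phenyl]-4-[4-(benzyloxy)benzyl]-5-[2,4-bis(benzyloxy)phenyl]oxolan-3-yl]methanol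
Product: 19 (2S,3S,4S,5R)-2-[4-(benzyloxy)phenyl]-4-[4-(benzyloxy)benzyl]-5-[2,4-bis(benzyloxy)phenyl]oxolane-3-carbaldehyde
Conditions: Dess–Martin periodinane, NaHCO3, CH2Cl2, 0 °C → rt
Reagents that add atoms: none
Why: Dess–Martin oxidation under buffered, non-basic conditions gives the beta-alkoxy aldehyde without enolisation; C3 is in any case trans to both neighbours, its favoured arrangement (the descriptor changes by priority only).

Step 13
Reactants: 20 4-bromobenzene-1,3-diol
Product: 21 2,4-bis(benzyloxy)-1-bromobenzene
Conditions: BnBr, K2CO3, DMF, rt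
Reagents that add atoms: benzyl bromide, BrCc1ccccc1
Why: Williamson O-benzylation of both phenols.

Step 14
Reactants: 19 (2S,3S,4S,5R)-2-[4-(benzyloxy)phenyl]-4-[4-(benzyloxy)benzyl]-5-[2,4-bis(benzyloxy)phenyl]oxolane-3-carbaldehyde; 21 2,4-bis(benzyloxy)-1-bromobenzene
Product: 23 [2,4-bis(benzyloxy)phenyl][(2S,3R,4S,5R)-2-[4-(benzyloxy)phenyl]-4-[4-(benzyloxy)benzyl]-5-[2,4-bis(benzyloxy)phenyl]oxolan-3-yl]methanol (both carbinol epimers), via arylmagnesium bromide 22 (not isolated)
Conditions: 21, Mg, THF, 40 °C; then 19, THF, −78 → 0 °C; aq. NH4Cl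
Reagents that add atoms: none
Why: Grignard formation by magnesium insertion, then 1,2-addition to the aldehyde at low temperature, where addition should outrun enolisation; the new carbinol center is removed in step 15.

Step 15
Reactants: 23 [2,4-bis(benzyloxy)phenyl][(2S,3R,4S,5R)-2-[4-(benzyloxy)phenyl]-4-[4-(benzyloxy)benzyl]-5-[2,4-bis(benzyloxy)phenyl]oxolan-3-yl]methanol
Product: 24 [2,4-bis(benzyloxy)phenyl][(2S,3S,4S,5R)-2-[4-(benzyloxy)phenyl]-4-[4-(benzyloxy)benzyl]-5-[2,4-bis(benzyloxy)phenyl]oxolan-3-yl]methanone
Conditions: Dess–Martin periodinane, NaHCO3, CH2Cl2, 0 °C → rt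
Reagents that add atoms: none
Why: Dess–Martin oxidation of the benzylic carbinol to the aryl ketone under buffered conditions that do not promote beta-elimination of O1.

Step 16
Reactants: 24 [2,4-bis(benzyloxy)phenyl][(2S,3S,4S,5R)-2-[4-(benzyloxy)phenyl]-4-[4-(benzyloxy)benzyl]-5-[2,4-bis(benzyloxy)phenyl]oxolan-3-yl]methanone
Product: 25 (2,4-dihydroxyphenyl)[(2S,3S,4S,5R)-5-(2,4-dihydroxyphenyl)-2-(4-hydroxyphenyl)-4-(4-hydroxybenzyl)oxolan-3-yl]methanone (CNP0181717.3)
Conditions: H2 (1 atm), 10% Pd/C, EtOAc/MeOH, rt
Reagents that add atoms: none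
Why: Hydrogenolysis of aryl benzyl ethers over Pd/C in neutral solvent is much faster than cleavage of the ring benzylic C–O bonds or reduction of the hydrogen-bonded 2-hydroxyaryl ketone; stopping at the uptake for six benzyl groups should give the target without acid or base.

## Compound list

1 | 4-(benzyloxy)benzaldehyde | O=Cc1ccc(OCc2ccccc2)cc1 | starting material
2 | (2-carboxyethyl)triphenylphosphonium bromide | OC(=O)CC[P+](c1ccccc1)(c1ccccc1)c1ccccc1.[Br-] | starting material
3 | potassium 3-(triphenylphosphoranylidene)propanoate (ylide carboxylate) | [K+].[O-]C(=O)CC=P(c1ccccc1)(c1ccccc1)c1ccccc1 | intermediate (not isolated)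
4 | (3E)-4-[4-(benzyloxy)phenyl]but-3-enoic acid | OC(=O)C/C=C/c1ccc(OCc2ccccc2)cc1 | intermediate
5 | (4S)-4-benzyl-1,3-oxazolidin-2-one | O=C1OC[C@H](Cc2ccccc2)N1 | starting material
6 | (3E)-4-[4-(benzyloxy)phenyl]but-3-enoic pivalic anhydride | CC(C)(C)C(=O)OC(=O)C/C=C/c1ccc(OCc2ccccc2)cc1 | intermediate (not isolated)
7 | (4S)-4-benzyl-3-{(3E)-4-[4-(benzyloxy)phenyl]but-3-enoyl}-1,3-oxazolidin-2-one | O=C1OC[C@H](Cc2ccccc2)N1C(=O)C/C=C/c1ccc(OCc2ccccc2)cc1 | intermediate
8 | dibutylboron (Z)-dienolate of 7 | CCCCB(CCCC)O/C(=C\C=C\c1ccc(OCc2ccccc2)cc1)N1[C@@H](Cc2ccccc2)COC1=O | intermediate (not isolated)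
9 | (4S)-4-benzyl-3-[(2S,3E)-4-[4-(benzyloxy)phenyl]-2-{(S)-[4-(benzyloxy)phenyl](hydroxy)methyl}but-3-enoyl]-1,3-oxazolidin-2-one | O[C@H](c1ccc(OCc2ccccc2)cc1)[C@@H](C(=O)N1[C@@H](Cc2ccccc2)COC1=O)/C=C/c1ccc(OCc2ccccc2)cc1 | intermediate
10 | (1S,2R,3E)-1,4-bis[4-(benzyloxy)phenyl]-2-(hydroxymethyl)but-3-en-1-ol | O[C@H](c1ccc(OCc2ccccc2)cc1)[C@@H](CO)/C=C/c1ccc(OCc2ccccc2)cc1 | intermediate
11 | (1S,2R,3E)-1,4-bis[4-(benzyloxy)phenyl]-2-{[(tert-butyldimethylsilyl)oxy]methyl}but-3-en-1-ol | O[C@H](c1ccc(OCc2ccccc2)cc1)[C@@H](CO[Si](C)(C)C(C)(C)C)/C=C/c1ccc(OCc2ccccc2)cc1 | intermediate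
12 | 2-(2,4-dihydroxyphenyl)acetic acid | OC(=O)Cc1ccc(O)cc1O | starting material
13 | benzyl 2-[2,4-bis(benzyloxy)phenyl]acetate | O=C(Cc1ccc(OCc2ccccc2)cc1OCc1ccccc1)OCc1ccccc1 | intermediate
14 | benzyl 2-[2,4-bis(benzyloxy)phenyl]-2-diazoacetate | [N-]=[N+]=C(C(=O)OCc1ccccc1)c1ccc(OCc2ccccc2)cc1OCc1ccccc1 | intermediate
15 | benzyl 2-[2,4-bis(benzyloxy)phenyl]-2-{[(1S,2R,3E)-1,4-bis[4-(benzyloxy)phenyl]-2-{[(tert-butyldimethylsilyl)oxy]methyl}but-3-en-1-yl]oxy}acetate (both epimers at the acetate carbon) | O=C(OCc1ccccc1)C(c1ccc(OCc2ccccc2)cc1OCc1ccccc1)O[C@H](c1ccc(OCc2ccccc2)cc1)[C@@H](CO[Si](C)(C)C(C)(C)C)/C=C/c1ccc(OCc2ccccc2)cc1 | intermediate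
16 | 2-[2,4-bis(benzyloxy)phenyl]-2-{[(1S,2R,3E)-1,4-bis[4-(benzyloxy)phenyl]-2-{[(tert-butyldimethylsilyl)oxy]methyl}but-3-en-1-yl]oxy}acetic acid (both epimers at the acid carbon) | OC(=O)C(c1ccc(OCc2ccccc2)cc1OCc1ccccc1)O[C@H](c1ccc(OCc2ccccc2)cc1)[C@@H](CO[Si](C)(C)C(C)(C)C)/C=C/c1ccc(OCc2ccccc2)cc1 | intermediate
17 | tert-butyl{[(2S,3R,4S,5R)-2-[4-(benzyloxy)phenyl]-4-[4-(benzyloxy)benzyl]-5-[2,4-bis(benzyloxy)phenyl]oxolan-3-yl]methoxy}dimethylsilane | CC(C)(C)[Si](C)(C)OC[C@H]1[C@H](Cc2ccc(OCc3ccccc3)cc2)[C@H](c2ccc(OCc3ccccc3)cc2OCc2ccccc2)O[C@@H]1c1ccc(OCc2ccccc2)cc1 | intermediate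
18 | [(2S,3R,4S,5R)-2-[4-(benzyloxy)phenyl]-4-[4-(benzyloxy)benzyl]-5-[2,4-bis(benzyloxy)phenyl]oxolan-3-yl]methanol | OC[C@H]1[C@H](Cc2ccc(OCc3ccccc3)cc2)[C@H](c2ccc(OCc3ccccc3)cc2OCc2ccccc2)O[C@@H]1c1ccc(OCc2ccccc2)cc1 | intermediate
19 | (2S,3S,4S,5R)-2-[4-(benzyloxy)phenyl]-4-[4-(benzyloxy)benzyl]-5-[2,4-bis(benzyloxy)phenyl]oxolane-3-carbaldehyde | O=C[C@H]1[C@H](Cc2ccc(OCc3ccccc3)cc2)[C@H](c2ccc(OCc3ccccc3)cc2OCc2ccccc2)O[C@@H]1c1ccc(OCc2ccccc2)cc1 | intermediate
20 | 4-bromobenzene-1,3-diol | Oc1ccc(Br)c(O)c1 | starting material
21 | 2,4-bis(benzyloxy)-1-bromobenzene | Brc1ccc(OCc2ccccc2)cc1OCc1ccccc1 | intermediate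
22 | [2,4-bis(benzyloxy)phenyl]magnesium bromide | Br[Mg]c1ccc(OCc2ccccc2)cc1OCc1ccccc1 | intermediate (not isolated)
23 | [2,4-bis(benzyloxy)phenyl][(2S,3R,4S,5R)-2-[4-(benzyloxy)phenyl]-4-[4-(benzyloxy)benzyl]-5-[2,4-bis(benzyloxy)phenyl]oxolan-3-yl]methanol (both carbinol epimers) | OC(c1ccc(OCc2ccccc2)cc1OCc1ccccc1)[C@H]1[C@H](Cc2ccc(OCc3ccccc3)cc2)[C@H](c2ccc(OCc3ccccc3)cc2OCc2ccccc2)O[C@@H]1c1ccc(OCc2ccccc2)cc1 | intermediate
24 | [2,4-bis(benzyloxy)phenyl][(2S,3S,4S,5R)-2-[4-(benzyloxy)phenyl]-4-[4-(benzyloxy)benzyl]-5-[2,4-bis(benzyloxy)phenyl]oxolan-3-yl]methanone | O=C(c1ccc(OCc2ccccc2)cc1OCc1ccccc1)[C@H]1[C@H](Cc2ccc(OCc3ccccc3)cc2)[C@H](c2ccc(OCc3ccccc3)cc2OCc2ccccc2)O[C@@H]1c1ccc(OCc2ccccc2)cc1 | intermediate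
25 | (2,4-dihydroxyphenyl)[(2S,3S,4S,5R)-5-(2,4-dihydroxyphenyl)-2-(4-hydroxyphenyl)-4-(4-hydroxybenzyl)oxolan-3-yl]methanone | O=C(c1ccc(O)cc1O)[C@H]1[C@H](Cc2ccc(O)cc2)[C@H](c2ccc(O)cc2O)O[C@@H]1c1ccc(O)cc1 | target

## Step count and least certain steps

Total step count: 16. Longest linear sequence: 13 steps (steps 1–5, 8–12 and 14–16, from aldehyde 1); steps 6–7 and step 13 are side branches.

**Step 10 (key step).** Three things could go wrong, in this order of likelihood:
- Hydrogen transfer to the C5 radical before it has cyclised, because a radical stabilised by O1 and a resorcinol ring adds slowly.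
- Insufficient facial selectivity at C5, where the cis preference is only a transition-state effect.
- One-electron oxidation or triplet sensitisation of the 4-alkoxystyrene by the excited photocatalyst, which would divert material or scramble the alkene geometry and thereby weaken C4 control.

The fallback changes the way the radical is made. It sets out from acid 16, which would be esterified with N-hydroxyphthalimide (DIC, catalytic DMAP) to the redox-active ester 1,3-dioxoisoindolin-2-yl 2-[2,4-bis(benzyloxy)phenyl]-2-{[(1S,2R,3E)-1,4-bis[4-(benzyloxy)phenyl]-2-{[(tert-butyldimethylsilyl)oxy]methyl}but-3-en-1-yl]oxy}acetate F1. This ester would be reduced with Ru(bpy)3(PF6)2, Hantzsch ester and i-Pr2NEt under blue light. The reductive manifold has no strongly oxidising excited state and a low triplet energy, and the Hantzsch ester is a slower hydrogen donor than a thiol. The same C5 radical would cyclise, and the fallback returns to the route at 17.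

**Step 8.** The most likely failure is diversion of the carbenoid into intramolecular C–H insertion at the benzylic CH2 of its own ortho benzyloxy group, a favourable 1,5 relationship, before the hindered secondary alcohol captures it. The fallback avoids carbenes. It sets out from diazo ester 14, which HBr in Et2O at 0 °C would convert into benzyl 2-[2,4-bis(benzyloxy)phenyl]-2-bromoacetate F2. Alcohol 11 would then be etherified with F2 under AgOTf and 2,6-di-tert-butylpyridine in CH2Cl2 at low temperature, a silver-assisted ionisation of the electron-rich benzylic bromide. The fallback returns at 15.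

**Step 14.** The most likely failure is enolisation of the beta-alkoxy aldehyde by the basic, ortho-substituted aryl Grignard reagent, which would return aldehyde or open the ring by beta-elimination of O1. The fallback changes the electrophile. It sets out from aldehyde 19, which would be oxidised (NaClO2, NaH2PO4, 2-methylbut-2-ene) to (2S,3S,4S,5R)-2-[4-(benzyloxy)phenyl]-4-[4-(benzyloxy)benzyl]-5-[2,4-bis(benzyloxy)phenyl]oxolane-3-carboxylic acid F3. Coupling with MeNHOMe·HCl and EDC would give (2S,3S,4S,5R)-2-[4-(benzyloxy)phenyl]-4-[4-(benzyloxy)benzyl]-5-[2,4-bis(benzyloxy)phenyl]-N-methoxy-N-methyloxolane-3-carboxamide F4. This less acidic Weinreb amide would be acylated by 22 through a stable chelate. The fallback returns at ketone 24 and bypasses 23 and step 15.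

**Step 16.** The most likely failure is over-reduction: hydrogenolytic cleavage of the ring C5–O1 (or C2–O1) bond, which becomes an ortho/para-hydroxybenzyl ether bond once the phenols are free, or reduction of the aryl ketone. The fallback is non-reductive: from 24, BCl3 with pentamethylbenzene as benzyl-cation scavenger in CH2Cl2 at −78 °C would give 25 directly. It needs short exposure and a cold quench because of the acid-labile C5 ether, and it makes no new intermediate.

## Further compounds

F1 | step 10 | 1,3-dioxoisoindolin-2-yl 2-[2,4-bis(benzyloxy)phenyl]-2-{[(1S,2R,3E)-1,4-bis[4-(benzyloxy)phenyl]-2-{[(tert-butyldimethylsilyl)oxy]methyl}but-3-en-1-yl]oxy}acetate (both epimers at the acetate carbon) | O=C(ON1C(=O)c2ccccc2C1=O)C(c1ccc(OCc2ccccc2)cc1OCc1ccccc1)O[C@H](c1ccc(OCc2ccccc2)cc1)[C@@H](CO[Si](C)(C)C(C)(C)C)/C=C/c1ccc(OCc2ccccc2)cc1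
F2 | step 8 | benzyl 2-[2,4-bis(benzyloxy)phenyl]-2-bromoacetate (racemic) | O=C(OCc1ccccc1)C(Br)c1ccc(OCc2ccccc2)cc1OCc1ccccc1
F3 | step 14 | (2S,3S,4S,5R)-2-[4-(benzyloxy)phenyl]-4-[4-(benzyloxy)benzyl]-5-[2,4-bis(benzyloxy)phenyl]oxolane-3-carboxylic acid | OC(=O)[C@H]1[C@H](Cc2ccc(OCc3ccccc3)cc2)[C@H](c2ccc(OCc3ccccc3)cc2OCc2ccccc2)O[C@@H]1c1ccc(OCc2ccccc2)cc1
F4 | step 14 | (2S,3S,4S,5R)-2-[4-(benzyloxy)phenyl]-4-[4-(benzyloxy)benzyl]-5-[2,4-bis(benzyloxy)phenyl]-N-methoxy-N-methyloxolane-3-carboxamide | CON(C)C(=O)[C@H]1[C@H](Cc2ccc(OCc3ccccc3)cc2)[C@H](c2ccc(OCc3ccccc3)cc2OCc2ccccc2)O[C@@H]1c1ccc(OCc2ccccc2)cc1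
F0 | step 16 | none | none
A1 | alternative 1 | (2S,3S,4S,5R)-2-[4-(benzyloxy)phenyl]-4-[4-(benzyloxy)benzyl]-5-[2,4-bis(benzyloxy)phenyl]oxolane-3-carbaldehyde (identical with 19) | O=C[C@H]1[C@H](Cc2ccc(OCc3ccccc3)cc2)[C@H](c2ccc(OCc3ccccc3)cc2OCc2ccccc2)O[C@@H]1c1ccc(OCc2ccccc2)cc1
A2 | alternative 1 | (4R,5R)-2-[2,4-bis(benzyloxy)phenyl]-4-[4-(benzyloxy)phenyl]-5-{(1Z)-3-[4-(benzyloxy)phenyl]prop-1-en-1-yl}-1,3-dioxolane (either acetal epimer) | C1(c2ccc(OCc3ccccc3)cc2OCc2ccccc2)O[C@H](c2ccc(OCc3ccccc3)cc2)[C@@H](/C=C\Cc2ccc(OCc3ccccc3)cc2)O1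
A3 | alternative 1 | (1R,2R,3Z)-1,5-bis[4-(benzyloxy)phenyl]pent-3-ene-1,2-diol | O[C@H](c1ccc(OCc2ccccc2)cc1)[C@H](O)/C=C\Cc1ccc(OCc2ccccc2)cc1
A4 | alternative 1 | 2,4-bis(benzyloxy)benzaldehyde | O=Cc1ccc(OCc2ccccc2)cc1OCc1ccccc1
A5 | alternative 2 | dimethyl (2R,4S,5R)-5-[2,4-bis(acetyloxy)phenyl]-2-[4-(benzyloxy)phenyl]-4-[4-(benzyloxy)benzyl]oxolane-3,3-dicarboxylate | COC(=O)C1(C(=O)OC)[C@H](Cc2ccc(OCc3ccccc3)cc2)[C@H](c2ccc(OC(C)=O)cc2OC(C)=O)O[C@@H]1c1ccc(OCc2ccccc2)cc1
A6 | alternative 2 | dimethyl (2S,3R)-2-[2,4-bis(acetyloxy)phenyl]-3-[4-(benzyloxy)benzyl]cyclopropane-1,1-dicarboxylate (trans) | COC(=O)C1(C(=O)OC)[C@H](Cc2ccc(OCc3ccccc3)cc2)[C@H]1c1ccc(OC(C)=O)cc1OC(C)=O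
A7 | alternative 3 | [2,4-bis(benzyloxy)phenyl][(2S,3S,4S,5R)-2-[4-(benzyloxy)phenyl]-4-[4-(benzyloxy)benzyl]-5-[2,4-bis(benzyloxy)phenyl]oxolan-3-yl]methanone (identical with 24) | O=C(c1ccc(OCc2ccccc2)cc1OCc1ccccc1)[C@H]1[C@H](Cc2ccc(OCc3ccccc3)cc2)[C@H](c2ccc(OCc3ccccc3)cc2OCc2ccccc2)O[C@@H]1c1ccc(OCc2ccccc2)cc1
A8 | alternative 3 | (2S,5S,6R)-4,6-bis[2,4-bis(benzyloxy)phenyl]-2-[4-(benzyloxy)phenyl]-5-[4-(benzyloxy)benzyl]-5,6-dihydro-2H-pyran | O1[C@H](c2ccc(OCc3ccccc3)cc2)C=C(c2ccc(OCc3ccccc3)cc2OCc2ccccc2)[C@H](Cc2ccc(OCc3ccccc3)cc2)[C@@H]1c1ccc(OCc2ccccc2)cc1OCc1ccccc1
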